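The target is the O-linked dehydro-dimer of a single monomer, a 2-ethyl-3-hydroxy-1,4-naphthoquinone. In the trione ring as in the quinone ring, the adjacent carbonyl carbons C3 and C4 form an oxalyl unit lying between the aromatic carbon C4a and the ethyl-bearing carbon C2. The key step exploits this by inserting diethyl oxalate between an aryllithium and a ketone enolate generated within one ortho-bromo butyrophenone, which closes the oxygenated six-membered ring through the C4a–C4 and C3–C2 bonds in one operation. Oxidative C2–O dimerisation of the resulting hydroxyquinone then creates the quaternary centre; chromatographic resolution and debenzylation complete the route.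

Key step: step 5

Remark on the chemistry: locants follow naphthalene numbering in each half (C1 is the carbonyl next to the ethyl-bearing C2, C4 the carbonyl on C4a). Hydroxyquinones are drawn as the tautomer of the target SMILES, whose stereocentre is read as (S). Commercial availability of compound 1 is assumed.

Step 1
Reactants: 1 3-bromo-4,5-dihydroxybenzaldehyde
Product: 2 3,4-bis(benzyloxy)-5-bromobenzaldehyde
Conditions: BnBr, K2CO3, DMF, 60 °C
Reagents that add atoms: benzyl bromide, BrCc1ccccc1
Why: Williamson O-alkylation of both acidic catechol hydroxyls by benzyl bromide under carbonate in DMF, with the aldehyde and the aryl bromide inert.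

Step 2
Reactants: 2 3,4-bis(benzyloxy)-5-bromobenzaldehyde
Product: 4 3,4-bis(benzyloxy)-5-bromophenol, via aryl formate 3 (not isolated)
Conditions: mCPBA, CH2Cl2, 20 °C; then K2CO3 (cat.), MeOH, 20 °C
Reagents that add atoms: 3-chloroperoxybenzoic acid (mCPBA), OOC(=O)c1cccc(Cl)c1
Why: Baeyer–Villiger (Dakin-type) oxidation, in which the aryl group made electron-rich by the para benzyloxy group migrates in preference to hydride to give the formate, which carbonate-catalysed methanolysis cleaves to the phenol.

Step 3
Reactants: 4 3,4-bis(benzyloxy)-5-bromophenol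
Product: 5 1,2,5-tris(benzyloxy)-3-bromobenzene
Conditions: BnBr, K2CO3, DMF, 60 °C
Reagents that add atoms: benzyl bromide, BrCc1ccccc1
Why: Williamson O-alkylation of the single phenol.

Step 4
Reactants: 5 1,2,5-tris(benzyloxy)-3-bromobenzene
Product: 6 1-[3,4,6-tris(benzyloxy)-2-bromophenyl]butan-1-one
Conditions: n-PrCO2H, (CF3CO)2O, 85% H3PO4 (cat.), MeCN, 20 °C
Reagents that add atoms: butanoic acid, CCCC(=O)O
Why: Friedel–Crafts acylation by the mixed butanoic trifluoroacetic anhydride without a metal Lewis acid that would cleave benzyl ethers; the ring carbon between Br and OBn is para to one benzyloxy group and ortho to another and should react first, whereas the other free carbon has two ortho donors and no para donor.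

Step 5
Reactants: 6 1-[3,4,6-tris(benzyloxy)-2-bromophenyl]butan-1-one
Product: 9 5,6,8-tris(benzyloxy)-2-ethyl-3-hydroxynaphthalene-1,4-dione, via potassium enolate 7 (not isolated), via aryllithium enolate 8 (not isolated)
Conditions: KH, THF, 0 °C; t-BuLi (2.1 equiv), −78 °C; (CO2Et)2 (1.05 equiv), −78 to 0 °C; then aq. HCl
Reagents that add atoms: diethyl oxalate, CCOC(=O)C(=O)OCC
Why: KH converts the ketone into its potassium enolate 7, which protects the carbonyl and makes C2 nucleophilic, and bromine–lithium exchange with t-BuLi then places an aryllithium at C4a, so that 8 is a 1,4-C,C-dinucleophile. The aryllithium adds to one carbonyl of diethyl oxalate (the future C4) and the enolate carbon then attacks the neighbouring ester carbonyl (the future C3) in a Dieckmann-type Claisen condensation; loss of two ethoxides and enolisation give the 2-hydroxy-1,4-quinone 9. The closest known reaction types are the cyclisation of dianions with oxalic acid diesters and the halogen–lithium exchange of enolate-protected bromo ketones. The one ring closed is the six-membered quinone ring, by a 6-exo-trig attack of the enolate carbon on the ester. No stereocentre is formed, since C2 is trigonal in 9 and becomes stereogenic only in step 6. The step needs metalation at C4a and not at the more acidic C7, which the bromine carried from 1 secures, and Claisen closure at C3 in preference to aldol closure at C4 to a five-membered ring, which is secured because C4 remains a tetrahedral hemiketal alkoxide at −78 °C and only the six-membered product can be deprotonated to a stable vinylogous carboxylate.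

Step 6
Reactants: 9 5,6,8-tris(benzyloxy)-2-ethyl-3-hydroxynaphthalene-1,4-dione (two molecules)
Product: 10 rac-5,6,8-tris(benzyloxy)-2-{[5,7,8-tris(benzyloxy)-3-ethyl-1,4-dioxo-1,4-dihydronaphthalen-2-yl]oxy}-2-ethylnaphthalene-1,3,4(2H)-trione
Conditions: PbO2, AcOH/CH2Cl2, 20 °C, dark
Reagents that add atoms: none
Why: Oxidative dehydrodimerisation of a 3-alkyl-2-hydroxy-1,4-naphthoquinone, the reaction type by which lapachol gives its so-called peroxide: one-electron oxidation by PbO2 gives a radical delocalised over C2 and the flanking oxygens, which should couple through the ethyl-bearing C2 of one unit and the C3 oxygen of another because C2–C2 coupling would join two fully substituted carbons, and since nothing biases the faces of C2 the new quaternary centre forms as a racemate that step 7 resolves.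

Step 7
Reactants: 10 rac-5,6,8-tris(benzyloxy)-2-{[5,7,8-tris(benzyloxy)-3-ethyl-1,4-dioxo-1,4-dihydronaphthalen-2-yl]oxy}-2-ethylnaphthalene-1,3,4(2H)-trione
Product: 11 (2S)-5,6,8-tris(benzyloxy)-2-{[5,7,8-tris(benzyloxy)-3-ethyl-1,4-dioxo-1,4-dihydronaphthalen-2-yl]oxy}-2-ethylnaphthalene-1,3,4(2H)-trione
Conditions: preparative HPLC, amylose tris(3,5-dimethylphenylcarbamate) stationary phase, hexane/i-PrOH, 20 °C
Reagents that add atoms: none
Why: Resolution of a racemate by preparative enantioselective chromatography: the enantiomers of 10, whose quaternary centre cannot epimerise, should differ in retention on the helical amylose carbamate selector, and the (S) enantiomer is to be identified by comparing its measured circular dichroism curve with the curve calculated for the (S) configuration.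

Step 8
Reactants: 11 (2S)-5,6,8-tris(benzyloxy)-2-{[5,7,8-tris(benzyloxy)-3-ethyl-1,4-dioxo-1,4-dihydronaphthalen-2-yl]oxy}-2-ethylnaphthalene-1,3,4(2H)-trione
Product: 12 (2S)-2-ethyl-2-[(3-ethyl-5,7,8-trihydroxy-1,4-dioxo-1,4-dihydronaphthalen-2-yl)oxy]-5,6,8-trihydroxynaphthalene-1,3,4(2H)-trione
Conditions: BCl3, C6HMe5, CH2Cl2, −78 °C; then H2O
Reagents that add atoms: none
Why: Lewis-acid ether cleavage with BCl3 and pentamethylbenzene as cation scavenger should remove all six aryl benzyl groups at low temperature (the peri ethers assisted by chelation to the neighbouring carbonyls) without any reducing agent, which matters because the C2–O linkage of the dimer is cleaved by reduction, and the quaternary centre has no acidic hydrogen and is not touched.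

Compound list
1 | 3-bromo-4,5-dihydroxybenzaldehyde | O=Cc1cc(O)c(O)c(Br)c1 | starting material
2 | 3,4-bis(benzyloxy)-5-bromobenzaldehyde | O=Cc1cc(OCc2ccccc2)c(OCc2ccccc2)c(Br)c1 | intermediate
3 | 3,4-bis(benzyloxy)-5-bromophenyl formate | O=COc1cc(OCc2ccccc2)c(OCc2ccccc2)c(Br)c1 | intermediate
4 | 3,4-bis(benzyloxy)-5-bromophenol | Oc1cc(OCc2ccccc2)c(OCc2ccccc2)c(Br)c1 | intermediate
5 | 1,2,5-tris(benzyloxy)-3-bromobenzene | Brc1cc(OCc2ccccc2)cc(OCc2ccccc2)c1OCc1ccccc1 | intermediate
6 | 1-[3,4,6-tris(benzyloxy)-2-bromophenyl]butan-1-one | CCCC(=O)c1c(Br)c(OCc2ccccc2)c(OCc2ccccc2)cc1OCc1ccccc1 | intermediate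
7 | potassium (1Z)-1-[3,4,6-tris(benzyloxy)-2-bromophenyl]but-1-en-1-olate | CC/C=C(\O[K])c1c(Br)c(OCc2ccccc2)c(OCc2ccccc2)cc1OCc1ccccc1 | intermediate
8 | potassium (1Z)-1-[3,4,6-tris(benzyloxy)-2-lithiophenyl]but-1-en-1-olate | CC/C=C(\O[K])c1c([Li])c(OCc2ccccc2)c(OCc2ccccc2)cc1OCc1ccccc1 | intermediate
9 | 5,6,8-tris(benzyloxy)-2-ethyl-3-hydroxynaphthalene-1,4-dione | CCC1=C(O)C(=O)c2c(OCc3ccccc3)c(OCc3ccccc3)cc(OCc3ccccc3)c2C1=O | intermediate
10 | rac-5,6,8-tris(benzyloxy)-2-{[5,7,8-tris(benzyloxy)-3-ethyl-1,4-dioxo-1,4-dihydronaphthalen-2-yl]oxy}-2-ethylnaphthalene-1,3,4(2H)-trione | CCC1=C(OC2(CC)C(=O)C(=O)c3c(OCc4ccccc4)c(OCc4ccccc4)cc(OCc4ccccc4)c3C2=O)C(=O)c2c(OCc3ccccc3)c(OCc3ccccc3)cc(OCc3ccccc3)c2C1=O | intermediate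
11 | (2S)-5,6,8-tris(benzyloxy)-2-{[5,7,8-tris(benzyloxy)-3-ethyl-1,4-dioxo-1,4-dihydronaphthalen-2-yl]oxy}-2-ethylnaphthalene-1,3,4(2H)-trione | CCC1=C(O[C@]2(CC)C(=O)C(=O)c3c(OCc4ccccc4)c(OCc4ccccc4)cc(OCc4ccccc4)c3C2=O)C(=O)c2c(OCc3ccccc3)c(OCc3ccccc3)cc(OCc3ccccc3)c2C1=O | intermediate
12 | (2S)-2-ethyl-2-[(3-ethyl-5,7,8-trihydroxy-1,4-dioxo-1,4-dihydronaphthalen-2-yl)oxy]-5,6,8-trihydroxynaphthalene-1,3,4(2H)-trione | CCC1=C(O[C@]2(CC)C(=O)C(=O)c3c(O)c(O)cc(O)c3C2=O)C(=O)c2c(O)c(O)cc(O)c2C1=O | target

Total step count: 8. Longest linear sequence: 8 steps (1 to 12; the two molecules of 9 joined in step 6 come from the same line).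

Steps most likely to fail

Step 6. The radical coupling may go through carbon–carbon bond formation or reversible oxygen–oxygen bond formation, or the hindered radical may be oxidised further, in place of the wanted carbon–oxygen coupling. The fallback sets out from 9 and comes back at 10, replacing the radical dimerisation by a two-electron O-alkylation. One half of 9 is brominated with N-bromosuccinimide (CH2Cl2, 0 °C) to the tertiary α-bromo trione, rac-5,6,8-tris(benzyloxy)-2-bromo-2-ethylnaphthalene-1,3,4(2H)-trione F1. The other half is converted with Ag2O into the silver salt of 9, F2. Combining F1 and F2 in toluene at 20 °C in the dark should give 10 by silver-assisted substitution of bromide by the quinonate oxygen.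

Step 5. The bromine–lithium exchange may be incomplete, the aryllithium may be protonated before it is captured, or the enolate may close onto the keto carbonyl (aldol, five-membered ring) in place of the ester. The fallback sets out from 6 and comes back at 9, making the two bonds in separate operations. Ketone 6 is condensed with diethyl oxalate (LiN(SiMe3)2, THF, −78 to 20 °C; Claisen condensation) to ethyl 3-[3,4,6-tris(benzyloxy)-2-bromobenzoyl]-2-oxopentanoate F3, so the C3–C2 bond exists before any aryl anion is made and aldol misclosure is excluded. F3 is then deprotonated with KH to its stabilised enolate and treated with t-BuLi at −78 °C. The aryllithium should attack the ester within the same molecule (Parham cyclisation, six-membered ring) and give 9 after acidification.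

Step 8. The C2–O linkage of the dimer may be cleaved under the Lewis acid, by chloride addition–elimination at the quinone carbon, in parallel with cleavage of the benzyl ethers. The fallback sets out from 9 and comes back at 12, removing the benzyl groups before the sensitive linkage exists. Monomer 9 is debenzylated with BCl3 and pentamethylbenzene (CH2Cl2, −78 °C) to 2-ethyl-3,5,6,8-tetrahydroxynaphthalene-1,4-dione F4. F4 is dimerised with PbO2 in AcOH to racemic 2-ethyl-2-[(3-ethyl-5,7,8-trihydroxy-1,4-dioxo-1,4-dihydronaphthalen-2-yl)oxy]-5,6,8-trihydroxynaphthalene-1,3,4(2H)-trione F5; only oxidation at the enol next to the ethyl group leads to a tertiary tricarbonyl radical. F5 is resolved by preparative HPLC on an immobilised amylose carbamate phase with an acidified eluent to give 12.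

Further compounds
F1 | step 6 | rac-5,6,8-tris(benzyloxy)-2-bromo-2-ethylnaphthalene-1,3,4(2H)-trione | CCC1(Br)C(=O)C(=O)c2c(OCc3ccccc3)c(OCc3ccccc3)cc(OCc3ccccc3)c2C1=O
F2 | step 6 | silver salt of 9 (silver 5,7,8-tris(benzyloxy)-3-ethyl-1,4-dioxo-1,4-dihydronaphthalen-2-olate) | CCC1=C([O-])C(=O)c2c(OCc3ccccc3)c(OCc3ccccc3)cc(OCc3ccccc3)c2C1=O.[Ag+]
F3 | step 5 | ethyl 3-[3,4,6-tris(benzyloxy)-2-bromobenzoyl]-2-oxopentanoate | CCOC(=O)C(=O)C(CC)C(=O)c1c(Br)c(OCc2ccccc2)c(OCc2ccccc2)cc1OCc1ccccc1
F4 | step 8 | 2-ethyl-3,5,6,8-tetrahydroxynaphthalene-1,4-dione | CCC1=C(O)C(=O)c2c(O)c(O)cc(O)c2C1=O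
F5 | step 8 | rac-2-ethyl-2-[(3-ethyl-5,7,8-trihydroxy-1,4-dioxo-1,4-dihydronaphthalen-2-yl)oxy]-5,6,8-trihydroxynaphthalene-1,3,4(2H)-trione | CCC1=C(OC2(CC)C(=O)C(=O)c3c(O)c(O)cc(O)c3C2=O)C(=O)c2c(O)c(O)cc(O)c2C1=O
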